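(The numbers were drawn at random within sensible limits; the result is computed.)

How much target stands at the outlet or at the end of each set-up, and which set-up gives most?

| setting | Sunday's | Wednesday's | Thursday's |
|---|---|---|---|
| starting material | 20 mM | 20 mM (fed, over 2.50 min) | 20 mM |
| capture agent | 0.400 mM | 0.400 mM | 0.400 mM |
| remark | a single well-mixed tank run continuously and read at steady state, 2.5 min in it on average | a stirred flask in which starting material is dosed at a steady rate over 2.50 min without added volume, worked up at 2.5 min | everything together in a closed stirred flask, run for 2.5 min |
| time |  | 2.5 min | 2.5 min |

    starting material → intermediate A (k1 = 0.050 s⁻¹)
    intermediate A → intermediate B (k2 = 0.0094 s⁻¹)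
    intermediate B → intermediate C (k3 = 0.85 s⁻¹)
    intermediate C → target (k4 = 0.0098 s⁻¹)
    intermediate B → side product (k5 = 0.046 s⁻¹)
    2 starting material → self-condensation product (k6 = 0.080 M⁻¹ s⁻¹)
    intermediate B + capture agent → trapped intermediate (k7 = 0.44 M⁻¹ s⁻¹)

- order of the set-ups by the amount of target at the outlet or at the end, in percent of the starting material put in, highest first (Sunday's / Wednesday's / Thursday's)
- amount of target at the outlet or at the end, in percent of the starting material put in, Sunday's
- amount of target at the outlet or at the end, in percent of the starting material put in, Wednesday's
- amount of target at the outlet or at the end, in percent of the starting material put in, Thursday's

- in percentages every species weighs as the starting material in it: one self-condensation product counts as two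
- a step written with two of one species runs at k times the square of its concentration and takes two of it each time
- the stated concentrations are those of everything mixed, before any reaction; amounts are the same in each set-up
- the feed brings no volume worth counting
- run time (Wednesday's): 2.5 min

I follow one molecule of starting material and climb the ladder of half-lives from the fastest rung. Intermediate B stands there: its half-life towards intermediate C is 0.82 s, far shorter than the 0.23 min of starting material, so it acts as a fork and not as a store. Its half-life towards side product is 0.25 min, and capture, pseudo-first-order at 1.76 × 10⁻⁴ s⁻¹ with the capture agent as charged, is far slower than that. The constant towards intermediate C divided by the sum of the rates out of intermediate B comes to 94.8%: this is the fork share, the chance that a molecule reaching the fork goes on towards target.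

On the next rung, starting material turns into intermediate A sooner than it self-condenses, whose first half-life at the full charge is 5.21 min. Above that stand intermediates A and C, at 1.2 min and 1.2 min. The 2.5 min of each set-up, an average stay in Sunday's tank, is twice that, so I expect molecules still on their way at the reading and target well under the fork share.

In Wednesday's flask the average molecule enters at 1.25 min, which leaves it half the time, so I put Wednesday's well below Thursday's. For Sunday's tank, each slow stage is passed with the chance kτ/(1+kτ), where τ is the average stay. Those chances times the fork share give 29.1%, with self-condensation not counted. My hand reckoning stops there.

The forecast gives Thursday's > Sunday's > Wednesday's, with 28.7% for Sunday's, a little under my figure, 12% for Wednesday's and 32.3% for Thursday's. It starts from the same fork: “B is short-lived (lifetime about 1 s), so it splits almost at once”.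

The simulation gives Thursday's > Sunday's > Wednesday's, with 28.7% for Sunday's, 12.0% for Wednesday's and 32.3% for Thursday's, as forecast.

So 32.3% in Thursday's flask is a reading along the way, with 29.0% still intermediate A and 31.8% intermediate C. At 25.0 min that flask holds 91.9% target, and the fork share applied to what remains after the 3.07% in self-condensation product gives 91.9%. The neighbour is Wednesday's flask read at 6.0 min. Setting aside its 9.09% of intermediate A, 0.0964% of intermediate B and 0.729% of self-condensation product, the fork share gives 85.4% beyond the fork on the target side, and that neighbour holds 66.6% target and 18.9% intermediate C, together 85.5%.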